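## Structural features

The target is a (2S)-flavanone: a chroman-4-one in which benzo ring A is fused to the dihydropyranone ring C, with the catechol ring B attached at C2. Ring A carries a free hydroxyl at C7 and a prenyl group at C8, so C8 lies between O1 and O7, and there is no oxygen at C5. Ring B carries hydroxyls at C3' and C4' and a prenyl group at C5', ortho to the C4' hydroxyl. C2 is the only stereocentre, with no neighbouring stereocentre to relay from; it is benzylic, bears O1 and lies β to the C4 carbonyl, so it can be lost by retro-oxa-Michael opening to the 2'-hydroxychalcone, a pathway eased by base and by a free C4' hydroxyl. The two trisubstituted prenyl alkenes are sensitive to strong acid (hydration, cyclisation onto a neighbouring free phenol to a 2,2-dimethylchroman) and to electrophilic oxidants, and the catechol is sensitive to oxidation. The real difficulty is to close ring C with absolute control at C2 while both prenyl groups are in place, and then to reach the ketone and the free phenols without base, hot acid or strong oxidants. The key step exploits the fact that O1–C2 and C3–C4 divide ring C into a four-atom unit O1–C8a–C4a–C4 (a ring A salicylaldehyde at the aldehyde oxidation level, with O7 para to C4a) and a two-carbon unit C2–C3 (a ring B styrene whose C4' oxygen is para to the carbon bonded to C2).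

## Logic of the disconnections

16 is traced to 15 by cutting the three O–Si bonds. The free catechol and the C7 phenol would not survive the oxidation and the acid steps, and as silyl ethers they are freed together by one reagent. This changes nothing in the skeleton but keeps every earlier intermediate non-polar and oxidation-resistant. The demand on the forward step is that no phenoxide is left standing next to the flavanone, since ring opening would erase C2.

15 is traced to 14 and then to 13 without cutting a skeletal bond: the C4 carbonyl becomes a C4 hydroxyl and then a C4 methoxy group. The reason is that the methoxy group is what the ring-forming step leaves at C4, one hydrolysis and one mild oxidation below the ketone, so no benzylic C–H oxidation is needed beside two prenyl groups. The gain is that the C4 configuration of 13 and 14 is irrelevant. The forward steps must ionise C4 and not C2, and must oxidise a benzylic alcohol in the presence of three trisubstituted alkenes.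

13 is cut at C3–C4 and at O1–C2, which opens ring C and gives 5 and 11 by way of the cation 12. This is the cut that removes the ring and the C2 stereocentre in one operation and leaves two benzene derivatives of similar size. The forward step must set C2 under catalyst control, must add through the vinyl CH2 and not through a prenyl alkene, and must use an acid that ionises the acetal faster than it protonates a prenyl group.

5 is traced to 4 by cutting the two C–OMe bonds of the acetal, 4 to 3 by cutting the O4–Si bond, and 3 to 1 and 2 by cutting the bond from C3 to the prenyl CH2. The cuts follow the reverse order of reactivity: the acetal is the most labile function and is made last, and the prenyl group goes on first where the resorcinol is most nucleophilic. The gain is a route of three steps from two bulk chemicals. The demands are regioselective C-alkylation between the two oxygens, silylation of O4 but not O2, and handling of 5 without acid.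

11 is traced to 10 by cutting the vinyl C=C bond, 10 to 8 and 9 by cutting the bond from C5 to the prenyl CH2, 8 to 7 by cutting two O–Si bonds, and 7 to 6 by cutting the O–CH3 bond. The bromine of 6 already marks the prenyl position and the aldehyde is the latent vinyl group, so no aromatic substitution has to be controlled. The demands are a coupling that delivers the prenyl group through its primary carbon beside a bulky silyloxy group, and an olefination that spares the aryl silyl ethers.

## Other disconnections considered

Alternative 1: The cut is at the two aryl–CH2 bonds, from C8 and from C5' to the prenyl groups, which are traced to the O7 and O4' ethers of the bis(1,1-dimethylallyl) ether A2.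
- Forward step: heating A2, with Eu(fod)3 if a lower temperature is wanted, would move both allyl units by [3,3] shifts with allylic transposition and give A1; fluoride would then free the C3' hydroxyl.
- In favour: the shift is concerted and predictable and needs no metal coupling on a hindered arene. The O4' unit can only go to C5', since C3' is blocked. The prenyl alkenes appear only at the end and never meet the acid of a ring-forming step; on this point the alternative is better than the chosen plan.
- Against: the O7 unit could migrate to C6 as well as to C8. Each tertiary allyl ether costs two operations (propargylation, semi-hydrogenation) and ionises easily. The catechol would have to be differentiated so that only O3' is silylated. Heat or the Lewis acid would act on a flavanone that gains free C7 and C4' hydroxyls as the shift proceeds, which opens the ring-opening channel at C2.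
- Comparison: the step would form two C–C bonds, as many as the chosen step, but it closes no ring and sets no stereocentre, so ring C and C2 would need a separate enantioselective synthesis before A2. As a bond-forming event it is mechanistically the more secure. In step count it would be longer: core synthesis with control of C2, selective protection, four ether-building operations, the shift and the deprotection.

Alternative 2: The cut is at O1–C8a, the aryl C–O bond of ring C.
- Forward step: CuI, a phenanthroline ligand and Cs2CO3 would couple the C2 alkoxide of the anti-1,3-diol A4 with the aryl bromide and give A3; oxidation at C4 and removal of the methoxymethyl groups would follow.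
- In favour: C2 would be made earlier by conventional asymmetric carbonyl chemistry and is not touched in the ring closure, because the C2–O bond is kept. The stereochemical security of the ring-forming step is therefore better than in the chosen plan. Ring size decides which hydroxyl reacts (six-membered against four-membered). No acid is present, so the prenyl groups are safe. C4 arrives as an alcohol, which saves the hydrolysis step of the chosen plan.
- Against: the bromide at C8a is flanked by the C8 prenyl group and the C4a side chain, a di-ortho-substituted halide that is a hard case for Ullmann-type etherification with a secondary alkoxide. Hot carbonate and copper can oxidise a benzylic alkoxide and reduce the C–Br bond. A4 needs a 1,2,3,4-tetrasubstituted bromoarene and two controlled carbinol centres, one of which is then destroyed. The final acetal removal needs protic acid, which threatens ortho-prenylphenols with chroman formation and is harsher than fluoride.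
- Comparison: one bond and one ring are formed, against two bonds, one ring and the stereocentre in the chosen step. The reaction class is known, which is an advantage over the unprecedented chosen step. The route would be several steps longer, because an asymmetric aldol union, a directed 1,3-anti reduction and a longer ring A synthesis come before the ring closure.

Alternative 3: The cut is at C4–C4a, the aryl ketone bond.
- Forward step: the acid A6 would be turned into its chloride with 1-chloro-N,N,2-trimethylpropenylamine under neutral conditions; catalytic Sc(OTf)3 beside a hindered pyridine would then acylate the only free ortho position of the aryl ether, para to O7, and give A5.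
- In favour: the ketone is formed directly, so C4 needs no adjustment and two steps are saved after ring closure; this is better than the chosen plan. The regiochemistry is unambiguous and electrophilic aromatic acylation is a familiar reaction class.
- Against: a β-aryloxy acyl electrophile with an electron-rich β-aryl group can expel the phenoxide (through a ketene or the acylium ion) and re-add it, which would erase C2. The Lewis acid may ionise the benzylic C–O bond. The acylium ion or liberated HCl could attack the prenyl alkenes. The C2–O bond of A6 would have to be made by an invertive Mitsunobu etherification of a benzylic alcohol with a hindered phenol, which is prone to partial ionisation. The acetates would have to be removed by base or a nucleophile from a flavanone with a C4' oxygen, a greater risk for C2 than buffered fluoride.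
- Comparison: one bond and one ring are formed, against two bonds, one ring and the stereocentre in the chosen step. The two plans are equal in that both close ring C under acid with both prenyl groups present. In step count the alternative would be similar or slightly longer: it shares the ring B aldehyde, needs an asymmetric C–C step, the etherification and an ester hydrolysis before the ring closure, and saves two steps after it.

Key step: step 8

Assumption: the sense of induction of the imidodiphosphorimidate acid cannot be deduced from first principles; whichever antipode of the acid proves to favour the (2S) product is taken.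

## Route

Step 1
Reactants: 1 2,4-dihydroxybenzaldehyde; 2 prenyl bromide (1-bromo-3-methylbut-2-ene)
Product: 3 2,4-dihydroxy-3-(3-methylbut-2-en-1-yl)benzaldehyde
Conditions: KOH (10 % aq), 0 °C → rt
Reagents that add atoms: none
Why: Phenolate C-alkylation in water, where hydrogen bonding to the phenolate oxygens favours attack through carbon and C3, flanked by both oxygens, is the most nucleophilic ring carbon; the C5 and O-alkylated isomers should be removed by chromatography at this cheap first stage.

Step 2
Reactants: 3 2,4-dihydroxy-3-(3-methylbut-2-en-1-yl)benzaldehyde
Product: 4 2-hydroxy-3-prenyl-4-(triisopropylsilyloxy)benzaldehyde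
Conditions: TIPSCl (1.05 equiv), imidazole, DMF, 0 °C → rt
Reagents that add atoms: triisopropylsilyl chloride, CC(C)[Si](Cl)(C(C)C)C(C)C
Why: Silylation of a phenol with a silyl chloride and imidazole; the 2-hydroxyl is held in a hydrogen bond to the aldehyde and is the less acidic, so one equivalent should go to O4, and the bulky group is chosen to resist loss from the cation of step 8.

Step 3
Reactants: 4 2-hydroxy-3-prenyl-4-(triisopropylsilyloxy)benzaldehyde
Product: 5 2-hydroxy-3-prenyl-4-(triisopropylsilyloxy)benzaldehyde dimethyl acetal
Conditions: HC(OMe)3, MeOH, PPTS (cat.), rt; Et3N, concentrate, short pad of basic Al2O3, use at once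
Reagents that add atoms: trimethyl orthoformate, COC(OC)OC; methanol, CO
Why: Acid-catalysed acetalisation with the orthoformate as dehydrating agent; the ortho-hydroxyl and the para-silyloxy group assist ionisation of the product, so it should be quenched with base, kept off silica gel and used without storage.

Step 4
Reactants: 6 5-bromovanillin (3-bromo-4-hydroxy-5-methoxybenzaldehyde)
Product: 7 3-bromo-4,5-dihydroxybenzaldehyde
Conditions: BBr3, CH2Cl2, −78 °C → rt; H2O
Reagents that add atoms: none
Why: Lewis acid O-demethylation of an aryl methyl ether: BBr3 complexes the ether oxygen and bromide removes the methyl group by SN2, while the aldehyde and the aryl bromide are inert.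

Step 5
Reactants: 7 3-bromo-4,5-dihydroxybenzaldehyde
Product: 8 3-bromo-4,5-bis(tert-butyldimethylsilyloxy)benzaldehyde
Conditions: TBSCl (2.5 equiv), imidazole, DMF, rt
Reagents that add atoms: tert-butyldimethylsilyl chloride, CC(C)(C)[Si](C)(C)Cl
Why: Silylation of both catechol hydroxyls with a silyl chloride and imidazole; silyl ethers suit the later acid and oxidation steps and the final common fluoride deprotection.

Step 6
Reactants: 8 3-bromo-4,5-bis(tert-butyldimethylsilyloxy)benzaldehyde; 9 tributyl(3-methylbut-2-en-1-yl)stannane
Product: 10 3,4-bis(tert-butyldimethylsilyloxy)-5-prenylbenzaldehyde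
Conditions: Pd(PPh3)4 (5 mol %), DMF, 95 °C
Reagents that add atoms: none
Why: Stille coupling: zerovalent palladium inserts into the C–Br bond, the prenyl group is transferred from tin and reductive elimination joins it to the ring through its primary carbon, the less hindered terminus; the neutral, fluoride-free conditions leave the aldehyde and the aryl silyl ethers intact.

Step 7
Reactants: 10 3,4-bis(tert-butyldimethylsilyloxy)-5-prenylbenzaldehyde
Product: 11 3,4-bis(tert-butyldimethylsilyloxy)-5-prenylstyrene
Conditions: Ph3PCH3Br, KOtBu, THF, 0 °C → rt
Reagents that add atoms: methyltriphenylphosphonium bromide, C[P+](c1ccccc1)(c1ccccc1)c1ccccc1.[Br-]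
Why: Wittig methylenation of the aldehyde by the non-stabilised ylide made in the flask; aryl silyl ethers tolerate the ylide at 0 °C.

Step 8
Reactants: 5 2-hydroxy-3-prenyl-4-(triisopropylsilyloxy)benzaldehyde dimethyl acetal (1.3 equiv); 11 3,4-bis(tert-butyldimethylsilyloxy)-5-prenylstyrene
Product: 13 (2S,4S)-2,4-cis-4-methoxy-8,5'-diprenyl-7-(triisopropylsilyloxy)-3',4'-bis(tert-butyldimethylsilyloxy)flavan, via ring A methoxycarbenium ion 12 (not isolated)
Conditions: imidodiphosphorimidate acid (two 3,3'-diaryl-BINOL units, N-triflyl groups; 5 mol %; antipode chosen for the 2S configuration), 5 Å molecular sieves, toluene, −60 → −40 °C; Et3N quench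
Reagents that add atoms: none
Why: Proposed new method: the confined acid protonates one methoxy group of 5, methanol leaves, and the ring A methoxycarbenium ion 12 (the O-protonated α-methoxy ortho-quinone methide) stays hydrogen-bonded through its phenol to the chiral anion; the terminal CH2 of 11 attacks the methide carbon (C3–C4) and the C2 benzylic cation, stabilised by the para silyloxy oxygen of ring B, is trapped by the phenol oxygen (O1–C2), which returns the proton to the catalyst. The closest known reaction types are chiral Brønsted acid-catalysed [4+2] cycloadditions of ortho-quinone methides with styrenes and the achiral acid-promoted salicylaldehyde–orthoformate–styrene synthesis of 4-alkoxyflavans; the new element is an acetal-derived, α-oxygenated methide under enantiocontrol. Ring C closes as the six-membered ring of an asynchronous inverse-demand hetero-[4+2] addition, C–C bond first and oxygen capture of the cation second. C2 is set by the face of the benzylic cation (equivalently of the styrene) that the phenol oxygen reaches inside the chiral ion pair, that is by the catalyst. C4 follows C2 through the endo-type arrangement of the (E)-oxocarbenium ion and is expected cis, but its configuration is not needed later. Regiochemistry is fixed by polarity, since only attack through CH2 gives an oxygen-stabilised benzylic cation. Chemoselectivity for the vinyl group over the three prenyl alkenes should follow from its unhindered terminus and the para-oxygen stabilisation of the cation, and the low temperature and the sieves (which take up methanol) are meant to keep the acid from protonating the prenyl groups or the free ortho-prenylphenol.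

Step 9
Reactants: 13 (2S,4S)-2,4-cis-4-methoxy-8,5'-diprenyl-7-(triisopropylsilyloxy)-3',4'-bis(tert-butyldimethylsilyloxy)flavan
Product: 14 (2S)-8,5'-diprenyl-7-(triisopropylsilyloxy)-3',4'-bis(tert-butyldimethylsilyloxy)flavan-4-ol (mixture of C4 epimers)
Conditions: PPTS (0.3 equiv), THF/H2O (5:1), 45 °C
Reagents that add atoms: water, O
Why: SN1 solvolysis: C4 is the only position whose cation is stabilised by both O1 (ortho) and O7 (para), so mild aqueous acid should exchange methoxy for hydroxy there without touching C2, the silyl ethers or the prenyl groups; both C4 epimers are useful.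

Step 10
Reactants: 14 (2S)-8,5'-diprenyl-7-(triisopropylsilyloxy)-3',4'-bis(tert-butyldimethylsilyloxy)flavan-4-ol
Product: 15 (2S)-8,5'-diprenyl-7-(triisopropylsilyloxy)-3',4'-bis(tert-butyldimethylsilyloxy)flavanone
Conditions: activated MnO2 (excess), CH2Cl2, rt
Reagents that add atoms: none
Why: Oxidation of a benzylic alcohol with MnO2, which is selective for benzylic and allylic alcohols and should leave the prenyl alkenes and the silyl ethers alone; both epimers converge on the ketone and C2 is not involved.

Step 11
Reactants: 15 (2S)-8,5'-diprenyl-7-(triisopropylsilyloxy)-3',4'-bis(tert-butyldimethylsilyloxy)flavanone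
Product: 16 (2S)-7,3',4'-trihydroxy-8,5'-diprenylflavanone (CNP0315050.1)
Conditions: Bu4NF/AcOH (1:1, 4 equiv), THF, 0 °C
Reagents that add atoms: none
Why: Fluoride cleavage of the three aryl silyl ethers; the acetic acid keeps the phenols protonated, so the base-induced retro-oxa-Michael opening that would racemise C2 should be suppressed.

## Compound list

1 | 2,4-dihydroxybenzaldehyde | O=Cc1ccc(O)cc1O | starting material
2 | prenyl bromide (1-bromo-3-methylbut-2-ene) | CC(C)=CCBr | starting material
3 | 2,4-dihydroxy-3-(3-methylbut-2-en-1-yl)benzaldehyde | O=Cc1ccc(O)c(CC=C(C)C)c1O | intermediate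
4 | 2-hydroxy-3-prenyl-4-(triisopropylsilyloxy)benzaldehyde | O=Cc1ccc(O[Si](C(C)C)(C(C)C)C(C)C)c(CC=C(C)C)c1O | intermediate
5 | 2-hydroxy-3-prenyl-4-(triisopropylsilyloxy)benzaldehyde dimethyl acetal | COC(OC)c1ccc(O[Si](C(C)C)(C(C)C)C(C)C)c(CC=C(C)C)c1O | intermediate
6 | 5-bromovanillin (3-bromo-4-hydroxy-5-methoxybenzaldehyde) | COc1cc(C=O)cc(Br)c1O | starting material
7 | 3-bromo-4,5-dihydroxybenzaldehyde | O=Cc1cc(O)c(O)c(Br)c1 | intermediate
8 | 3-bromo-4,5-bis(tert-butyldimethylsilyloxy)benzaldehyde | O=Cc1cc(Br)c(O[Si](C)(C)C(C)(C)C)c(O[Si](C)(C)C(C)(C)C)c1 | intermediate
9 | tributyl(3-methylbut-2-en-1-yl)stannane | CCCC[Sn](CCCC)(CCCC)CC=C(C)C | starting material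
10 | 3,4-bis(tert-butyldimethylsilyloxy)-5-prenylbenzaldehyde | O=Cc1cc(CC=C(C)C)c(O[Si](C)(C)C(C)(C)C)c(O[Si](C)(C)C(C)(C)C)c1 | intermediate
11 | 3,4-bis(tert-butyldimethylsilyloxy)-5-prenylstyrene | C=Cc1cc(CC=C(C)C)c(O[Si](C)(C)C(C)(C)C)c(O[Si](C)(C)C(C)(C)C)c1 | intermediate
12 | ring A methoxycarbenium ion (O-protonated α-methoxy ortho-quinone methide, paired with the chiral anion) | C[O+]=Cc1ccc(O[Si](C(C)C)(C(C)C)C(C)C)c(CC=C(C)C)c1O | intermediate
13 | (2S,4S)-2,4-cis-4-methoxy-8,5'-diprenyl-7-(triisopropylsilyloxy)-3',4'-bis(tert-butyldimethylsilyloxy)flavan | CO[C@H]1C[C@@H](c2cc(CC=C(C)C)c(O[Si](C)(C)C(C)(C)C)c(O[Si](C)(C)C(C)(C)C)c2)Oc2c(CC=C(C)C)c(O[Si](C(C)C)(C(C)C)C(C)C)ccc12 | intermediate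
14 | (2S)-8,5'-diprenyl-7-(triisopropylsilyloxy)-3',4'-bis(tert-butyldimethylsilyloxy)flavan-4-ol, mixture of C4 epimers | OC1C[C@@H](c2cc(CC=C(C)C)c(O[Si](C)(C)C(C)(C)C)c(O[Si](C)(C)C(C)(C)C)c2)Oc2c(CC=C(C)C)c(O[Si](C(C)C)(C(C)C)C(C)C)ccc12 | intermediate
15 | (2S)-8,5'-diprenyl-7-(triisopropylsilyloxy)-3',4'-bis(tert-butyldimethylsilyloxy)flavanone | O=C1C[C@@H](c2cc(CC=C(C)C)c(O[Si](C)(C)C(C)(C)C)c(O[Si](C)(C)C(C)(C)C)c2)Oc2c(CC=C(C)C)c(O[Si](C(C)C)(C(C)C)C(C)C)ccc12 | intermediate
16 | (2S)-7,3',4'-trihydroxy-8,5'-diprenylflavanone (CNP0315050.1) | CC(C)=CCc1cc([C@@H]2CC(=O)c3ccc(O)c(CC=C(C)C)c3O2)cc(O)c1O | target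

## Step count and least certain steps

Total: 11 steps. Longest linear sequence: 8 steps (6 → 16 through steps 4, 5, 6, 7, 8, 9, 10 and 11); the branch from 1 contributes 3 steps before the union.

Step 8 (key step, proposed new method).
- What may go wrong: protonation of a prenyl alkene, in particular ring closure of the free ortho-prenylphenol of 5 or 12 to a dimethylchroman; cationic oligomerisation of the electron-rich styrene; capture of the methide by a prenyl alkene; and poor facial selectivity at C2, because the ion pair is held by a single hydrogen bond and the para-silyloxy group makes the cation long-lived and loosely bound. Released methanol may also slow the catalyst.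
- Fallback (known chemistry), from 4 and 11, returning at 15: the acid-promoted three-component condensation of 4, HC(OMe)3 and 11 (Sc(OTf)3 cat., CH2Cl2, 0 °C) should give the racemic 2,4-cis-4-methoxyflavan trisilyl ether F1. The conditions of steps 9 and 10 should lead through the racemic flavan-4-ol trisilyl ether F2 to the racemic flavanone trisilyl ether F3. Kinetic resolution of F3 by asymmetric transfer hydrogenation (RuCl(p-cymene)[(R,R)-TsDPEN], HCO2H/Et3N, rt) should reduce the (2R) ketone to the (2R,4R)-cis-flavan-4-ol trisilyl ether F4 and leave the (2S) ketone, which is 15.

Step 1.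
- What may go wrong: alkylation at C5 and on oxygen, and double alkylation, because the phenolate is ambident and the product remains nucleophilic; the material throughput would then be low.
- Fallback, from 1, returning at 3: selective O4 alkylation with 3-chloro-3-methylbut-1-yne (DBU, CuCl2 cat., MeCN, 0 °C) should give 2-hydroxy-4-(2-methylbut-3-yn-2-yloxy)benzaldehyde F5. Semi-hydrogenation (H2, Pd/CaCO3 poisoned with Pb(OAc)2, quinoline, EtOAc) should give 2-hydroxy-4-(2-methylbut-3-en-2-yloxy)benzaldehyde F6. Aromatic Claisen rearrangement (N,N-diethylaniline, 130 °C) should deliver the allyl unit to C3, the position favoured by the bond fixation of the chelated salicylaldehyde, and give 3.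

Step 3.
- What may go wrong: reversion to the aldehyde or premature ionisation and self-condensation during concentration and handling, because the ortho-hydroxyl and the para-silyloxy group both assist loss of methoxide.
- Fallback, from 4, returning at 5: acetylation (Ac2O, pyridine, DMAP cat.) should give 2-acetoxy-3-prenyl-4-(triisopropylsilyloxy)benzaldehyde F7. Acetalisation under the conditions of step 3 should give 2-acetoxy-3-prenyl-4-(triisopropylsilyloxy)benzaldehyde dimethyl acetal F8, which lacks the assisting hydroxyl and can be purified and stored. Aminolysis of the aryl acetate (n-PrNH2, THF, 0 °C; aqueous wash) should release 5 under basic conditions just before step 8.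

Step 6.
- What may go wrong: transfer of the prenyl group through its tertiary terminus, giving the 1,1-dimethylallyl isomer, and slow oxidative addition beside the bulky silyloxy group, with loss of the stannane by protodestannylation.
- Fallback, from 8, returning at 10: Stille coupling with allyltributylstannane (Pd(PPh3)4, DMF, 95 °C), where the two allyl termini are equivalent, should give 3-allyl-4,5-bis(tert-butyldimethylsilyloxy)benzaldehyde F9. Cross-metathesis with 2-methylbut-2-ene (second-generation Grubbs catalyst, CH2Cl2, 40 °C) should convert the allyl into the prenyl group and give 10.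

Step 9.
- What may go wrong: slow ionisation with the weak acid, or loss of a proton from the C4 cation to give the flav-3-ene instead of capture by water; a stronger acid would start to hydrate the prenyl groups.
- Fallback, from 13, returning at 15: oxidative cleavage of the doubly activated benzylic methyl ether with DDQ (CH2Cl2/pH 7 buffer, 0 °C), by hydride abstraction from C4 and hydrolysis of the oxocarbenium ion, should give 15 directly and bypass 14. The competing process there would be hydride abstraction from the benzylic allylic CH2 groups.

## Further compounds

F1 | step 8 | racemic 2,4-cis-4-methoxy-8,5'-diprenyl-7-(triisopropylsilyloxy)-3',4'-bis(tert-butyldimethylsilyloxy)flavan | COC1CC(c2cc(CC=C(C)C)c(O[Si](C)(C)C(C)(C)C)c(O[Si](C)(C)C(C)(C)C)c2)Oc2c(CC=C(C)C)c(O[Si](C(C)C)(C(C)C)C(C)C)ccc12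
F2 | step 8 | racemic 8,5'-diprenyl-7-(triisopropylsilyloxy)-3',4'-bis(tert-butyldimethylsilyloxy)flavan-4-ol | OC1CC(c2cc(CC=C(C)C)c(O[Si](C)(C)C(C)(C)C)c(O[Si](C)(C)C(C)(C)C)c2)Oc2c(CC=C(C)C)c(O[Si](C(C)C)(C(C)C)C(C)C)ccc12
F3 | step 8 | racemic 8,5'-diprenyl-7-(triisopropylsilyloxy)-3',4'-bis(tert-butyldimethylsilyloxy)flavanone | O=C1CC(c2cc(CC=C(C)C)c(O[Si](C)(C)C(C)(C)C)c(O[Si](C)(C)C(C)(C)C)c2)Oc2c(CC=C(C)C)c(O[Si](C(C)C)(C(C)C)C(C)C)ccc12
F4 | step 8 | (2R,4R)-2,4-cis-8,5'-diprenyl-7-(triisopropylsilyloxy)-3',4'-bis(tert-butyldimethylsilyloxy)flavan-4-ol | O[C@@H]1C[C@H](c2cc(CC=C(C)C)c(O[Si](C)(C)C(C)(C)C)c(O[Si](C)(C)C(C)(C)C)c2)Oc2c(CC=C(C)C)c(O[Si](C(C)C)(C(C)C)C(C)C)ccc12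
F5 | step 1 | 2-hydroxy-4-(2-methylbut-3-yn-2-yloxy)benzaldehyde | O=Cc1ccc(OC(C)(C)C#C)cc1O
F6 | step 1 | 2-hydroxy-4-(2-methylbut-3-en-2-yloxy)benzaldehyde | O=Cc1ccc(OC(C)(C)C=C)cc1O
F7 | step 3 | 2-acetoxy-3-prenyl-4-(triisopropylsilyloxy)benzaldehyde | CC(=O)Oc1c(C=O)ccc(O[Si](C(C)C)(C(C)C)C(C)C)c1CC=C(C)C
F8 | step 3 | 2-acetoxy-3-prenyl-4-(triisopropylsilyloxy)benzaldehyde dimethyl acetal | COC(OC)c1ccc(O[Si](C(C)C)(C(C)C)C(C)C)c(CC=C(C)C)c1OC(C)=O
F9 | step 6 | 3-allyl-4,5-bis(tert-butyldimethylsilyloxy)benzaldehyde | O=Cc1cc(CC=C)c(O[Si](C)(C)C(C)(C)C)c(O[Si](C)(C)C(C)(C)C)c1
F0 | step 9 | none | none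
A1 | alternative 1 | (2S)-7,4'-dihydroxy-8,5'-diprenyl-3'-(tert-butyldimethylsilyloxy)flavanone | CC(C)=CCc1cc([C@@H]2CC(=O)c3ccc(O)c(CC=C(C)C)c3O2)cc(O[Si](C)(C)C(C)(C)C)c1O
A2 | alternative 1 | (2S)-7,4'-bis(2-methylbut-3-en-2-yloxy)-3'-(tert-butyldimethylsilyloxy)flavanone | c1cc([C@@H]2CC(=O)c3ccc(OC(C)(C)C=C)cc3O2)cc(O[Si](C)(C)C(C)(C)C)c1OC(C)(C)C=C
A3 | alternative 2 | (2S,4S)-2,4-cis-7,3',4'-tris(methoxymethoxy)-8,5'-diprenylflavan-4-ol | O[C@H]1C[C@@H](c2cc(CC=C(C)C)c(OCOC)c(OCOC)c2)Oc2c(CC=C(C)C)c(OCOC)ccc12
A4 | alternative 2 | (1S,3S)-1-[2-bromo-4-(methoxymethoxy)-3-prenylphenyl]-3-[3,4-bis(methoxymethoxy)-5-prenylphenyl]propane-1,3-diol | O[C@@H](C[C@H](O)c1cc(CC=C(C)C)c(OCOC)c(OCOC)c1)c1ccc(OCOC)c(CC=C(C)C)c1Br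
A5 | alternative 3 | (2S)-3',4'-diacetoxy-7-(triisopropylsilyloxy)-8,5'-diprenylflavanone | CC(C)=CCc1cc([C@@H]2CC(=O)c3ccc(O[Si](C(C)C)(C(C)C)C(C)C)c(CC=C(C)C)c3O2)cc(OC(C)=O)c1OC(C)=O
A6 | alternative 3 | (3S)-3-(3,4-diacetoxy-5-prenylphenyl)-3-[2-prenyl-3-(triisopropylsilyloxy)phenoxy]propanoic acid | CC(C)=CCc1cc([C@H](CC(=O)O)Oc2cccc(O[Si](C(C)C)(C(C)C)C(C)C)c2CC=C(C)C)cc(OC(C)=O)c1OC(C)=O
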